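The constants are assumed; no experiment stands behind them.

**Supply ratio.** I start from a ratio: partner arriving at the starting material against second substrate arriving there.

in all of them: solid reagent 1.10 equiv; time 6.0 h
- Monday's: starting material 0.10 M; second substrate 1.00 equiv; everything together at the start
- Thursday's: starting material 0.10 M (fed, over 4.0 h); second substrate 1.00 equiv; all else is in the flask from the start; the feed brings no volume worth counting
- Saturday's: starting material 0.10 M; second substrate 1.00 equiv (fed, over 4.0 h); all else is in the flask from the start; the feed brings no volume worth counting

    coupling partner + target → over-reaction product (k1 = 2.83 × 10⁻⁴ L mol⁻¹ s⁻¹)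
    starting material + coupling partner → target (k2 = 0.0599 L mol⁻¹ s⁻¹)
    solid reagent ⇌ coupling partner, rate k3*(cs3 - [coupling partner]) while solid is left; crystals form when [coupling partner] > cs3 (cs3 = 0.069 M, k3 = 1.50 × 10⁻⁴ s⁻¹)
    starting material + second substrate → cross product (k4 = 0.0179 L mol⁻¹ s⁻¹)
    target ⇌ isomer of the product (K5 = 0.340, k5 = 0.00171 s⁻¹)
    second substrate + coupling partner → second product (k6 = 0.107 L mol⁻¹ s⁻¹)

- as a solid, counted per litre of solution: solid reagent
- at the start none of the solid reagent is in solution
- run time (Monday's): 6.0 h

- the best flask by amount of target, in percent of the starting material charged; "all alike" if 1.5 percentage points covers them all (Monday's / Thursday's / Saturday's / all alike)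
- amount of target at the end, in percent of the starting material charged, Monday's
- amount of target at the end, in percent of the starting material charged, Thursday's
- amount of target at the end, in percent of the starting material charged, Saturday's

**Two supplies.** With little partner in solution, the solid delivers 0.0373 M h⁻¹, and a steady feed of a full charge brings 0.0250 M h⁻¹. That gives 59.8%, the partner share: dissolving rate over the sum of dissolving and feed rates.

**Saturday's curve.** In Saturday's, the fed second substrate has a pseudo-first-order lifetime of 9.31 min against the charged starting material, far shorter than the feed time, so I let it react as it arrives. I then draw target plus isomer in Saturday's climbing straight at 0.0373 M h⁻¹, and I put the knee, where c(starting material) reaches zero in my estimate, near 1.61 h. Beyond it I draw the line flat. The forward half-life of target by the isomer step, way back not counted, is 0.11 h in Monday's; that step is first order, and this half-life is short against the run, so I let target keep 74.6% of that pool. I reckon 44.7%.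

**Monday's crossing.** In Monday's, the cross rate starts 17.3 times the dissolving rate, but it falls with the product of c(starting material) and c(second substrate). At equal concentrations of these two, partner divides 35.9% to starting material. In my estimate for Monday's, the cross rate therefore meets partner's flow to starting material at c(starting material) = 0.0144 M, and I take that as a rough pool: 10.8%.

**Thursday's ceiling.** In Thursday's, I let both supplies eat the second substrate until about the same knee. Counting all partner beyond that share as target plus isomer, I estimate a ceiling for Thursday's: under 37.4%. My choice is Saturday's.

**Forecast.** The forecast names Saturday's, with 13.5% for Monday's, 36% for Thursday's and 42% for Saturday's, holding that “feeding either one suppresses that cross reaction, and feeding the second substrate does so best”. My Saturday's stands higher and my Monday's lower.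

**Outcome.** The simulation gives Saturday's: 13.9% for Monday's, 32.0% for Thursday's, 48.0% for Saturday's. In Saturday's, target and isomer together reach 64.3% against a partner share of 59.8%, with 20% of the second substrate unused. The neighbour of Saturday's, charged 0.250 equiv of second substrate, has a partner share of 85.6%, which gives 63.9% as target; that flask ends at 65.7%.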